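(All runs come from a simulation for substances that don't exist; the scatter is artificial.)

An equal charge of J and X tempts a chemist to book the two out together and to read a flat end as a spent reagent, and over this flask two colleagues fell out on exactly that.

all flasks: J 1.7 M

|  | X | remark | time |
|---|---|---|---|
| Friday's | 1.7 M | the very flask that is asked about, followed so far |  |
| flask | 1.70 M |  | 5.0 h |

- Friday's (time / min: G / %, D / %, J / %): 10.0: 12.8, 17.9, 69.0; 15.0: 24.0, 49.9, 27.1; 20.0: 25.8, 64.7, 10.2; 30.0: 25.7, 72.3, 0.7; 50.0: 25.8, 74.1, 0.5; 80.0: 25.3, 73.9, 0; 120: 26.2, 74.3, 0.1

(scatter of a reading: 0.3 percentage points)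

- percentages count the J that a species holds: one D counts as two
- candidate steps: J + X + G -> 2 G; J + X -> G; J + G -> D
- the reaction counts as stopped when no species that holds the J changes by six tenths of a point or more over the second half of the time

- the state of affairs at 5.0 h: stopped, and by what, or still going (X has run out first / it is still moving / all of J has reacted)
- the G standing at 5.0 h, as a percentage of the J charged
- the D standing at 5.0 h, as a percentage of the J charged

The first counts one X for each J reacted: in Friday's run J reads 0.5% at 50.0 min, so in her book X stands at the same figure of its equal charge, G and D are flat from then on, and the flask has stopped with X run out. The second counts by product: each G has cost one X, and each D, which the percentages count as two J, has cost one X as well. So he keeps an X bill, the X spent as a share of the J charged, which is the G share plus half the D share, and which Friday's readings at 50.0 min put at 62.9%. On 1.7 M of J that comes to 1.07 M of X against 1.70 M charged, so 37.1% of the X should still stand when J is gone, which makes J the limiting reagent.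

The forecast is his: all of J has reacted, with G at 25.8% and D at 74.2%, on the ground “With no J left, none of the candidate steps can run”.

At 5.00 h the flask gives all of J has reacted, with G at 26.0% and D at 74.0%. X stands at 37% of its charge, and the bill had left 37.1%.

    J + X + G → 2 G (k = 0.00550 L² mol⁻² s⁻¹)
    J + X → G (k = 4.40 × 10⁻⁶ L mol⁻¹ s⁻¹)
    J + G → D (k = 0.00350 L mol⁻¹ s⁻¹)

Her one-to-one count holds for the J that ends as G, 26.0% in this flask, and more of the J ends so in the neighbouring flask with 2.9 M of X on the same 1.7 M of J, where G at 54.9% stands above D at 45.1%. The bill of that neighbour is 77.4%, higher than the 62.9% read for this flask on Friday. On the neighbour's J that bill comes to 1.32 M of X and leaves 54.6% of the X charged, and the neighbour holds X at 54.6% of its own charge at 5.00 h.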